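**Plan** (labdane numbering: C2 ester carbon, C3H2, C4 gem-dimethyl carbon, C5/C10 ring fusion, C7=C8, C9 side-chain carbon, C13 methine, C15 carboxyl)
1. Retrosynthesis: cut the angelate C–O bond and lower C15 to the alcohol level; then cut C2–C3, C4–C5 and C9–C10 in one cationic event, which releases 2-methylpropene and an acyclic (Z,E)-dienyl acetal; cut that chain at the Z olefin C10=C5 ([2,3] shift), at C6–C7 behind the E olefin C8=C9 ([3,3] shift) and at C9 (aldehyde from (R)-citronellol).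
2. Enabling feature: in ring A the unit C3H2–C4(CH3)2 is a 2-methylpropene molecule lying between the oxygen-bearing C2 (an acetal carbon in disguise) and C5, the terminus of a trisubstituted olefin C5=C10 whose other end is the quaternary C10; the 5,10-cis fusion with H-5, H-9 and the C10 methyl on one face and the C2 oxygen on the other is what chair-like closure of a Z,E-diene gives.
3. Forward: (R)-citronellol → C9 aldehyde → isopropenyl addition and Johnson–Claisen (E olefin, C5 aldehyde) → isopropenyl addition and [2,3]-Wittig–Still (Z olefin, C2 alcohol) → chiral dioxane acetal; ring A and then ring B form in step 11; auxiliary removal, angeloylation, desilylation and oxidation of C15 finish the route.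
4. Stereochemistry: C13 from citronellol; C2 from the (2R,4R)-pentane-2,4-diol acetal; C5, C10 and C9 relayed from C2 through olefin geometry (Z → cis fusion, E → H-9 on the methyl face) in chair transition states; the Z ester geometry is carried in with angelic acid.

Key step: step 11

Remark: the target is read as (2S,5R,9R,10S,13R) with a Z (angelate) ester; the sense of induction of the pentanediol acetal is taken from the usual model (TiCl4 on the oxygen next to the axial methyl, attack with inversion), which makes the (2R,4R)-diol the one that leads to 2S.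

Step 1
Reactants: 1 (R)-citronellol [(3R)-3,7-dimethyloct-6-en-1-ol]
Product: 2 tert-butyl{[(3R)-3,7-dimethyloct-6-en-1-yl]oxy}diphenylsilane
Conditions: TBDPSCl, imidazole, DMF, rt
Reagents that add atoms: tert-butyl(chloro)diphenylsilane, CC(C)(C)[Si](Cl)(c1ccccc1)c1ccccc1
Why: Imidazole-promoted silylation of the primary alcohol (silyl ether protection) holds C15 at the alcohol level under a group that should survive ozone, organometallic reagents, KH and TiCl4 at −78 °C; the C13 stereocentre is not touched.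

Step 2
Reactants: 2 tert-butyl{[(3R)-3,7-dimethyloct-6-en-1-yl]oxy}diphenylsilane
Product: 4 (4R)-6-[(tert-butyldiphenylsilyl)oxy]-4-methylhexanal, via ozonide 3 (not isolated)
Conditions: O3, CH2Cl2, −78 °C; then PPh3, −78 °C → rt
Reagents that add atoms: ozone, [O-][O+]=O
Why: Ozonolysis with reductive work-up cleaves the only olefin and turns its inner carbon into the aldehyde that becomes C9; no stereocentre is formed.

Step 3
Reactants: 4 (4R)-6-[(tert-butyldiphenylsilyl)oxy]-4-methylhexanal; 5 isopropenylmagnesium bromide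
Product: 6 (6R)-8-[(tert-butyldiphenylsilyl)oxy]-2,6-dimethyloct-1-en-3-ol (both C3 epimers)
Conditions: CH2=C(CH3)MgBr (5), THF, −78 → 0 °C; then aq NH4Cl
Reagents that add atoms: none
Why: Grignard 1,2-addition to the aldehyde gives the 2-methylallylic alcohol needed for the [3,3] step; the new carbinol centre forms without control, which does not matter because it becomes an sp2 carbon in step 4.

Step 4
Reactants: 6 (6R)-8-[(tert-butyldiphenylsilyl)oxy]-2,6-dimethyloct-1-en-3-ol; 7 triethyl orthoacetate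
Product: 9 ethyl (4E,8R)-10-[(tert-butyldiphenylsilyl)oxy]-4,8-dimethyldec-4-enoate, via ketene acetal 8 (not isolated)
Conditions: CH3C(OEt)3 (7, excess), EtCO2H (cat.), 140 °C, EtOH distilled off
Reagents that add atoms: none
Why: Johnson–Claisen orthoester rearrangement, a [3,3] shift through a chair in which the chain on the carbinol carbon sits equatorial, should give the E trisubstituted olefin (the future C8=C9) and adds C6 and C5.

Step 5
Reactants: 9 ethyl (4E,8R)-10-[(tert-butyldiphenylsilyl)oxy]-4,8-dimethyldec-4-enoate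
Product: 11 (4E,8R)-10-[(tert-butyldiphenylsilyl)oxy]-4,8-dimethyldec-4-enal, via aluminium hemiacetal 10 (not isolated)
Conditions: i-Bu2AlH (1.1 equiv), CH2Cl2, −78 °C; then aq potassium sodium tartrate
Reagents that add atoms: none
Why: Partial reduction of the ester: at −78 °C the tetrahedral aluminium hemiacetal should persist and release the aldehyde only on work-up.

Step 6
Reactants: 11 (4E,8R)-10-[(tert-butyldiphenylsilyl)oxy]-4,8-dimethyldec-4-enal; 5 isopropenylmagnesium bromide
Product: 12 (6E,10R)-12-[(tert-butyldiphenylsilyl)oxy]-2,6,10-trimethyldodeca-1,6-dien-3-ol (both C3 epimers)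
Conditions: CH2=C(CH3)MgBr (5), THF, −78 → 0 °C; then aq NH4Cl
Reagents that add atoms: none
Why: Second Grignard 1,2-addition; the uncontrolled carbinol centre (the future C5) is erased in step 8.

Step 7
Reactants: 12 (6E,10R)-12-[(tert-butyldiphenylsilyl)oxy]-2,6,10-trimethyldodeca-1,6-dien-3-ol; 13 tributyl(iodomethyl)stannane
Product: 14 tributyl({[(6E,10R)-12-[(tert-butyldiphenylsilyl)oxy]-2,6,10-trimethyldodeca-1,6-dien-3-yl]oxy}methyl)stannane
Conditions: KH, THF, 0 °C; then Bu3SnCH2I (13), 18-crown-6 (cat.), 0 °C → rt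
Reagents that add atoms: none
Why: Williamson etherification of the potassium alkoxide with the primary iodide gives the stannylmethyl ether without touching the olefins or the silyl ether.

Step 8
Reactants: 14 tributyl({[(6E,10R)-12-[(tert-butyldiphenylsilyl)oxy]-2,6,10-trimethyldodeca-1,6-dien-3-yl]oxy}methyl)stannane
Product: 16 (3Z,7E,11R)-13-[(tert-butyldiphenylsilyl)oxy]-3,7,11-trimethyltrideca-3,7-dien-1-ol, via lithiomethyl ether 15 (not isolated)
Conditions: n-BuLi, THF, −78 °C; then aq NH4Cl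
Reagents that add atoms: none
Why: Tin–lithium exchange sets off the [2,3]-Wittig–Still rearrangement; in its envelope transition state the chain on the carbinol carbon lies pseudoaxial to avoid the 2-methyl group, which should give the Z trisubstituted olefin (the future C10=C5) and delivers C2 as a primary alcohol.

Step 9
Reactants: 16 (3Z,7E,11R)-13-[(tert-butyldiphenylsilyl)oxy]-3,7,11-trimethyltrideca-3,7-dien-1-ol
Product: 17 (3Z,7E,11R)-13-[(tert-butyldiphenylsilyl)oxy]-3,7,11-trimethyltrideca-3,7-dienal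
Conditions: Dess–Martin periodinane, NaHCO3, CH2Cl2, 0 °C; crude product used at once
Reagents that add atoms: none
Why: Buffered periodinane oxidation of the primary alcohol is neutral and fast, so the β,γ-unsaturated aldehyde should be obtained without migration of the Z olefin into conjugation.

Step 10
Reactants: 17 (3Z,7E,11R)-13-[(tert-butyldiphenylsilyl)oxy]-3,7,11-trimethyltrideca-3,7-dienal; 18 (2R,4R)-pentane-2,4-diol
Product: 19 (4R,6R)-2-{(2Z,6E,10R)-12-[(tert-butyldiphenylsilyl)oxy]-2,6,10-trimethyldodeca-2,6-dien-1-yl}-4,6-dimethyl-1,3-dioxane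
Conditions: 18, pyridinium p-toluenesulfonate (cat.), MgSO4, CH2Cl2, 0 °C → rt
Reagents that add atoms: none
Why: Mild acid-catalysed acetalization with water removal; the diol is C2-symmetric, so the acetal carbon is not a stereocentre and a single dioxane should form.

Step 11
Reactants: 19 (4R,6R)-2-{(2Z,6E,10R)-12-[(tert-butyldiphenylsilyl)oxy]-2,6,10-trimethyldodeca-2,6-dien-1-yl}-4,6-dimethyl-1,3-dioxane; 20 2-methylpropene
Product: 24 (2R,4R)-4-{[(2S,4aR,8R,8aS)-8-{(3R)-5-[(tert-butyldiphenylsilyl)oxy]-3-methylpentyl}-4,4,7,8a-tetramethyl-1,2,3,4,4a,5,8,8a-octahydronaphthalen-2-yl]oxy}pentan-2-ol, via acyclic C4 cation 21 (not isolated), via monocyclic C10 cation 22 (not isolated), via bicyclic C8 cation 23 (not isolated)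
Conditions: 20 (4 equiv), 2,4,6-trimethylpyridine (1 equiv), CH2Cl2 (dilute), −78 °C, TiCl4 (3 equiv) added last; then aq NaHCO3
Reagents that add atoms: none
Why: Proposed new method: TiCl4 opens the dioxane at the oxygen next to its axial methyl and the CH2 terminus of 2-methylpropene attacks C2 with inversion (new C2–C3 bond) to give the tertiary C4 cation 21; C5 of the Z olefin then bonds to C4 (new C4–C5 bond, cation 22 at C10), C9 of the E olefin bonds to C10 (cation 23 at C8), and loss of the axial H-7 to the pyridine base ends the cascade. The closest known reaction types are the acetal-initiated cation–olefin polycyclization of chiral pentanediol acetals and the TiCl4-mediated Prins-type addition of allylsilanes and olefins to such acetals; the only new element is that a free olefin is taken up between the acetal carbon and the polyene, which is argued from the nucleophilicity of 2-methylpropene being close to that of the trisubstituted olefins that open these acetals intramolecularly. Ring A closes 6-endo-trig (C4 onto C5=C10) and ring B closes 6-endo-trig (C10 onto C9=C8), both through chairs. C2 (S) is set by the (R,R)-acetal template; C5 and C10 follow from anti addition across the Z olefin (cis fusion) on the face that keeps the bulky C2 alkoxy group equatorial and away from the axial C10 methyl in the ring A chair; C9 follows from the E olefin in a chair ring B, which puts H-9 on the face of the C10 methyl. The step needs the activated acetal to meet 2-methylpropene before any internal olefin and the C4 cation to cyclize before a second 2-methylpropene adds: the substrate secures the first because its nearer olefin is β,γ to C2 (only a three- or four-membered ring could form) and the farther one could only close a seven- or eight-membered ring, and the second because ring closure is a six-membered intramolecular attack on a trisubstituted olefin. Loss of H-7 in preference to a proton of the C8 methyl or H-9 is supported only by the alignment of axial H-7 with the empty orbital and the hindrance of H-9, and is the weak point of the step.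

Step 12
Reactants: 24 (2R,4R)-4-{[(2S,4aR,8R,8aS)-8-{(3R)-5-[(tert-butyldiphenylsilyl)oxy]-3-methylpentyl}-4,4,7,8a-tetramethyl-1,2,3,4,4a,5,8,8a-octahydronaphthalen-2-yl]oxy}pentan-2-ol
Product: 26 (2S,4aR,8R,8aS)-8-{(3R)-5-[(tert-butyldiphenylsilyl)oxy]-3-methylpentyl}-4,4,7,8a-tetramethyl-1,2,3,4,4a,5,8,8a-octahydronaphthalen-2-ol, via β-alkoxy ketone 25 (not isolated)
Conditions: Dess–Martin periodinane, CH2Cl2, rt; then K2CO3, MeOH, rt
Reagents that add atoms: none
Why: Oxidation of the free secondary alcohol of the auxiliary arm and base-induced β-elimination (E1cB) of the resulting β-alkoxy ketone is the standard removal of the pentanediol template; the C2–O bond is not broken, so C2 keeps its configuration.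

Step 13
Reactants: 26 (2S,4aR,8R,8aS)-8-{(3R)-5-[(tert-butyldiphenylsilyl)oxy]-3-methylpentyl}-4,4,7,8a-tetramethyl-1,2,3,4,4a,5,8,8a-octahydronaphthalen-2-ol; 27 angelic acid [(2Z)-2-methylbut-2-enoic acid]
Product: 28 (2S,4aR,8R,8aS)-8-{(3R)-5-[(tert-butyldiphenylsilyl)oxy]-3-methylpentyl}-4,4,7,8a-tetramethyl-1,2,3,4,4a,5,8,8a-octahydronaphthalen-2-yl (2Z)-2-methylbut-2-enoate
Conditions: 27, 2,4,6-trichlorobenzoyl chloride, Et3N, toluene, rt; then 26, 80 °C
Reagents that add atoms: none
Why: Yamaguchi-type esterification through the mixed 2,4,6-trichlorobenzoic anhydride, run without a nucleophilic pyridine catalyst, should acylate the unhindered equatorial C2 alcohol and keep the Z geometry of the angeloyl group.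

Step 14
Reactants: 28 (2S,4aR,8R,8aS)-8-{(3R)-5-[(tert-butyldiphenylsilyl)oxy]-3-methylpentyl}-4,4,7,8a-tetramethyl-1,2,3,4,4a,5,8,8a-octahydronaphthalen-2-yl (2Z)-2-methylbut-2-enoate
Product: 29 (2S,4aR,8R,8aS)-8-[(3R)-5-hydroxy-3-methylpentyl]-4,4,7,8a-tetramethyl-1,2,3,4,4a,5,8,8a-octahydronaphthalen-2-yl (2Z)-2-methylbut-2-enoate
Conditions: HF·pyridine, pyridine, THF, 0 °C → rt
Reagents that add atoms: none
Why: Fluoride cleavage of the Si–O bond under buffered conditions frees the C15 alcohol and should leave the angelate and the trisubstituted olefin alone.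

Step 15
Reactants: 29 (2S,4aR,8R,8aS)-8-[(3R)-5-hydroxy-3-methylpentyl]-4,4,7,8a-tetramethyl-1,2,3,4,4a,5,8,8a-octahydronaphthalen-2-yl (2Z)-2-methylbut-2-enoate
Product: 31 (3R)-3-methyl-5-[(1R,4aR,7S,8aS)-2,5,5,8a-tetramethyl-7-{[(2Z)-2-methylbut-2-enoyl]oxy}-1,4,4a,5,6,7,8,8a-octahydronaphthalen-1-yl]pentanoic acid, via aldehyde 30 (not isolated)
Conditions: TEMPO (cat.), PhI(OAc)2 (2.2 equiv), MeCN/H2O, rt
Reagents that add atoms: water, O
Why: Oxoammonium (TEMPO) oxidation of the primary alcohol to the aldehyde and, through its hydrate, to the acid is selective for the primary carbinol and should spare the secondary ester and both olefins.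

**Compound list**
1 | (R)-citronellol, (3R)-3,7-dimethyloct-6-en-1-ol | C[C@@H](CCO)CCC=C(C)C | starting material
2 | tert-butyl{[(3R)-3,7-dimethyloct-6-en-1-yl]oxy}diphenylsilane | CC(C)=CCC[C@@H](C)CCO[Si](c1ccccc1)(c1ccccc1)C(C)(C)C | intermediate
3 | 3-{(3R)-5-[(tert-butyldiphenylsilyl)oxy]-3-methylpentyl}-5,5-dimethyl-1,2,4-trioxolane (ozonide, both epimers at the ring carbon) | CC1(C)OOC(CC[C@@H](C)CCO[Si](c2ccccc2)(c2ccccc2)C(C)(C)C)O1 | intermediate (not isolated)
4 | (4R)-6-[(tert-butyldiphenylsilyl)oxy]-4-methylhexanal | O=CCC[C@@H](C)CCO[Si](c1ccccc1)(c1ccccc1)C(C)(C)C | intermediate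
5 | isopropenylmagnesium bromide, CH2=C(CH3)MgBr | C=C(C)[Mg]Br | starting material
6 | (6R)-8-[(tert-butyldiphenylsilyl)oxy]-2,6-dimethyloct-1-en-3-ol (both C3 epimers) | C=C(C)C(O)CC[C@@H](C)CCO[Si](c1ccccc1)(c1ccccc1)C(C)(C)C | intermediate
7 | triethyl orthoacetate | CCOC(C)(OCC)OCC | starting material
8 | tert-butyl{[(3R)-6-[(1-ethoxyethenyl)oxy]-3,7-dimethyloct-7-en-1-yl]oxy}diphenylsilane (ketene acetal) | C=C(OCC)OC(CC[C@@H](C)CCO[Si](c1ccccc1)(c1ccccc1)C(C)(C)C)C(C)=C | intermediate (not isolated)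
9 | ethyl (4E,8R)-10-[(tert-butyldiphenylsilyl)oxy]-4,8-dimethyldec-4-enoate | CCOC(=O)CC/C(C)=C/CC[C@@H](C)CCO[Si](c1ccccc1)(c1ccccc1)C(C)(C)C | intermediate
10 | {[(4E,8R)-10-[(tert-butyldiphenylsilyl)oxy]-1-ethoxy-4,8-dimethyldec-4-en-1-yl]oxy}bis(2-methylpropyl)alumane (aluminium hemiacetal) | CCOC(O[Al](CC(C)C)CC(C)C)CC/C(C)=C/CC[C@@H](C)CCO[Si](c1ccccc1)(c1ccccc1)C(C)(C)C | intermediate (not isolated)
11 | (4E,8R)-10-[(tert-butyldiphenylsilyl)oxy]-4,8-dimethyldec-4-enal | O=CCC/C(C)=C/CC[C@@H](C)CCO[Si](c1ccccc1)(c1ccccc1)C(C)(C)C | intermediate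
12 | (6E,10R)-12-[(tert-butyldiphenylsilyl)oxy]-2,6,10-trimethyldodeca-1,6-dien-3-ol (both C3 epimers) | C=C(C)C(O)CC/C(C)=C/CC[C@@H](C)CCO[Si](c1ccccc1)(c1ccccc1)C(C)(C)C | intermediate
13 | tributyl(iodomethyl)stannane | CCCC[Sn](CCCC)(CCCC)CI | starting material
14 | tributyl({[(6E,10R)-12-[(tert-butyldiphenylsilyl)oxy]-2,6,10-trimethyldodeca-1,6-dien-3-yl]oxy}methyl)stannane | C=C(C)C(OC[Sn](CCCC)(CCCC)CCCC)CC/C(C)=C/CC[C@@H](C)CCO[Si](c1ccccc1)(c1ccccc1)C(C)(C)C | intermediate
15 | ({[(6E,10R)-12-[(tert-butyldiphenylsilyl)oxy]-2,6,10-trimethyldodeca-1,6-dien-3-yl]oxy}methyl)lithium | [Li]COC(CC/C(C)=C/CC[C@@H](C)CCO[Si](c1ccccc1)(c1ccccc1)C(C)(C)C)C(C)=C | intermediate (not isolated)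
16 | (3Z,7E,11R)-13-[(tert-butyldiphenylsilyl)oxy]-3,7,11-trimethyltrideca-3,7-dien-1-ol | OCC/C(C)=C\CC/C(C)=C/CC[C@@H](C)CCO[Si](c1ccccc1)(c1ccccc1)C(C)(C)C | intermediate
17 | (3Z,7E,11R)-13-[(tert-butyldiphenylsilyl)oxy]-3,7,11-trimethyltrideca-3,7-dienal | O=CC/C(C)=C\CC/C(C)=C/CC[C@@H](C)CCO[Si](c1ccccc1)(c1ccccc1)C(C)(C)C | intermediate
18 | (2R,4R)-pentane-2,4-diol | C[C@@H](O)C[C@@H](C)O | starting material
19 | (4R,6R)-2-{(2Z,6E,10R)-12-[(tert-butyldiphenylsilyl)oxy]-2,6,10-trimethyldodeca-2,6-dien-1-yl}-4,6-dimethyl-1,3-dioxane | C[C@@H]2C[C@@H](C)OC(C/C(C)=C\CC/C(C)=C/CC[C@@H](C)CCO[Si](c1ccccc1)(c1ccccc1)C(C)(C)C)O2 | intermediate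
20 | 2-methylpropene | C=C(C)C | starting material
21 | acyclic tertiary C4 cation formed by addition of 2-methylpropene to C2 (2S; ring-opened auxiliary arm bound as Cl4Ti alkoxide, zwitterion) | C[C+](C)C[C@H](O[C@H](C)C[C@@H](C)O[Ti-](Cl)(Cl)(Cl)Cl)C/C(C)=C\CC/C(C)=C/CC[C@@H](C)CCO[Si](c1ccccc1)(c1ccccc1)C(C)(C)C | intermediate (not isolated)
22 | monocyclic C10 cation, ring A closed (2R,5S; same titanium-bound arm) | C[C@@H](O[Ti-](Cl)(Cl)(Cl)Cl)C[C@@H](C)O[C@H]1CC(C)(C)[C@@H](CC/C(C)=C/CC[C@@H](C)CCO[Si](c2ccccc2)(c2ccccc2)C(C)(C)C)[C+](C)C1 | intermediate (not isolated)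
23 | bicyclic C8 cation, rings A and B closed (2S,5R,9R,10R; same titanium-bound arm) | C[C@@H](O[Ti-](Cl)(Cl)(Cl)Cl)C[C@@H](C)O[C@H]1CC(C)(C)[C@H]2CC[C+](C)[C@@H](CC[C@@H](C)CCO[Si](c3ccccc3)(c3ccccc3)C(C)(C)C)[C@@]2(C)C1 | intermediate (not isolated)
24 | (2R,4R)-4-{[(2S,4aR,8R,8aS)-8-{(3R)-5-[(tert-butyldiphenylsilyl)oxy]-3-methylpentyl}-4,4,7,8a-tetramethyl-1,2,3,4,4a,5,8,8a-octahydronaphthalen-2-yl]oxy}pentan-2-ol | C[C@@H](O)C[C@@H](C)O[C@H]1CC(C)(C)[C@H]2CC=C(C)[C@@H](CC[C@@H](C)CCO[Si](c3ccccc3)(c3ccccc3)C(C)(C)C)[C@@]2(C)C1 | intermediate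
25 | (4R)-4-{[(2S,4aR,8R,8aS)-8-{(3R)-5-[(tert-butyldiphenylsilyl)oxy]-3-methylpentyl}-4,4,7,8a-tetramethyl-1,2,3,4,4a,5,8,8a-octahydronaphthalen-2-yl]oxy}pentan-2-one | CC(=O)C[C@@H](C)O[C@H]1CC(C)(C)[C@H]2CC=C(C)[C@@H](CC[C@@H](C)CCO[Si](c3ccccc3)(c3ccccc3)C(C)(C)C)[C@@]2(C)C1 | intermediate (not isolated)
26 | (2S,4aR,8R,8aS)-8-{(3R)-5-[(tert-butyldiphenylsilyl)oxy]-3-methylpentyl}-4,4,7,8a-tetramethyl-1,2,3,4,4a,5,8,8a-octahydronaphthalen-2-ol | O[C@H]1CC(C)(C)[C@H]2CC=C(C)[C@@H](CC[C@@H](C)CCO[Si](c3ccccc3)(c3ccccc3)C(C)(C)C)[C@@]2(C)C1 | intermediate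
27 | angelic acid, (2Z)-2-methylbut-2-enoic acid | C/C=C(/C)C(=O)O | starting material
28 | (2S,4aR,8R,8aS)-8-{(3R)-5-[(tert-butyldiphenylsilyl)oxy]-3-methylpentyl}-4,4,7,8a-tetramethyl-1,2,3,4,4a,5,8,8a-octahydronaphthalen-2-yl (2Z)-2-methylbut-2-enoate | C/C=C(/C)C(=O)O[C@H]1CC(C)(C)[C@H]2CC=C(C)[C@@H](CC[C@@H](C)CCO[Si](c3ccccc3)(c3ccccc3)C(C)(C)C)[C@@]2(C)C1 | intermediate
29 | (2S,4aR,8R,8aS)-8-[(3R)-5-hydroxy-3-methylpentyl]-4,4,7,8a-tetramethyl-1,2,3,4,4a,5,8,8a-octahydronaphthalen-2-yl (2Z)-2-methylbut-2-enoate | C/C=C(/C)C(=O)O[C@H]1CC(C)(C)[C@H]2CC=C(C)[C@@H](CC[C@@H](C)CCO)[C@@]2(C)C1 | intermediate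
30 | (2S,4aR,8R,8aS)-4,4,7,8a-tetramethyl-8-[(3R)-3-methyl-5-oxopentyl]-1,2,3,4,4a,5,8,8a-octahydronaphthalen-2-yl (2Z)-2-methylbut-2-enoate | C/C=C(/C)C(=O)O[C@H]1CC(C)(C)[C@H]2CC=C(C)[C@@H](CC[C@@H](C)CC=O)[C@@]2(C)C1 | intermediate (not isolated)
31 | (3R)-3-methyl-5-[(1R,4aR,7S,8aS)-2,5,5,8a-tetramethyl-7-{[(2Z)-2-methylbut-2-enoyl]oxy}-1,4,4a,5,6,7,8,8a-octahydronaphthalen-1-yl]pentanoic acid, i.e. (2S,5R,9R,10S,13R)-2-angeloyloxy-5,10-cis-labd-7-en-15-oic acid | C/C=C(/C)C(=O)O[C@H]1CC(C)(C)[C@H]2CC=C(C)[C@@H](CC[C@@H](C)CC(=O)O)[C@@]2(C)C1 | target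

Total step count: 15. Longest linear sequence: 15 steps, from 1 to 31.

**Steps most likely to fail**

Step 11 (proposed new method). Several processes could spoil it: a second 2-methylpropene may add to the C4 cation before ring A closes (oligomerization); the C4 cation may lose a proton instead of cyclizing; the acetal may ionize to a free oxocarbenium ion so that template control at C2 erodes; the C8 cation may lose a methyl proton or undergo a 1,2-shift, so that the olefin does not end at C7=C8. The fallback uses known chemistry and forms the two bonds in two operations. It sets out from 19: Hosomi–Sakurai opening of the chiral acetal with trimethyl(2-methylallyl)silane (TiCl4, CH2Cl2, −78 °C) sets C2 and the C2–C3 bond and gives (2R,4R)-4-{[(4S,6Z,10E,14R)-16-[(tert-butyldiphenylsilyl)oxy]-2,6,10,14-tetramethylhexadeca-1,6,10-trien-4-yl]oxy}pentan-2-ol F1. Markovnikov protonation of its 1,1-disubstituted olefin with SnCl4 and 2-methoxyphenol (1:1, CH2Cl2, −78 °C) then starts a conventional Brønsted-acid polyene bicyclization that forms C4–C5 and C9–C10 and comes back to the route at 24.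

Step 9 (and the acetalization that follows it). The β,γ-olefin may migrate into conjugation with the aldehyde, with loss of the Z geometry, during oxidation, handling or acid-catalysed acetal formation. The fallback never passes through the free aldehyde. It sets out from 11: Still–Gennari olefination with ethyl 2-[bis(2,2,2-trifluoroethoxy)phosphoryl]propanoate (KN(SiMe3)2, 18-crown-6, THF, −78 °C) gives ethyl (2Z,6E,10R)-12-[(tert-butyldiphenylsilyl)oxy]-2,6,10-trimethyldodeca-2,6-dienoate F2. Reduction with i-Bu2AlH gives (2Z,6E,10R)-12-[(tert-butyldiphenylsilyl)oxy]-2,6,10-trimethyldodeca-2,6-dien-1-ol F3, and CBr4/PPh3 gives {[(3R,6E,10Z)-12-bromo-3,7,11-trimethyldodeca-6,10-dien-1-yl]oxy}(tert-butyl)diphenylsilane F4. Alkylation of 2-lithio-1,3-dithiane (THF, −78 °C) gives 2-{(2Z,6E,10R)-12-[(tert-butyldiphenylsilyl)oxy]-2,6,10-trimethyldodeca-2,6-dien-1-yl}-1,3-dithiane F5. Oxidative exchange of the dithiane for the dioxane with PhI(OCOCF3)2 in MeCN in the presence of diol 18 comes back to the route at 19.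

Step 13. The 2-methylbut-2-enoyl unit may isomerize from Z to E (addition–elimination of chloride or amine at C3 of the activated acid) during activation or acyl transfer. The fallback builds the Z olefin on the ester. It sets out from 26: esterification with 2-[bis(2,2,2-trifluoroethoxy)phosphoryl]propanoic acid (dicyclohexylcarbodiimide, DMAP, CH2Cl2) gives (2S,4aR,8R,8aS)-8-{(3R)-5-[(tert-butyldiphenylsilyl)oxy]-3-methylpentyl}-4,4,7,8a-tetramethyl-1,2,3,4,4a,5,8,8a-octahydronaphthalen-2-yl 2-[bis(2,2,2-trifluoroethoxy)phosphoryl]propanoate F6. Still–Gennari olefination with acetaldehyde (KN(SiMe3)2, 18-crown-6, THF, −78 °C) comes back to the route at 28.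

Further compounds
F1 | step 11 | (2R,4R)-4-{[(4S,6Z,10E,14R)-16-[(tert-butyldiphenylsilyl)oxy]-2,6,10,14-tetramethylhexadeca-1,6,10-trien-4-yl]oxy}pentan-2-ol | C=C(C)C[C@H](O[C@H](C)C[C@@H](C)O)C/C(C)=C\CC/C(C)=C/CC[C@@H](C)CCO[Si](c1ccccc1)(c1ccccc1)C(C)(C)C
F2 | step 9 | ethyl (2Z,6E,10R)-12-[(tert-butyldiphenylsilyl)oxy]-2,6,10-trimethyldodeca-2,6-dienoate | CCOC(=O)/C(C)=C\CC/C(C)=C/CC[C@@H](C)CCO[Si](c1ccccc1)(c1ccccc1)C(C)(C)C
F3 | step 9 | (2Z,6E,10R)-12-[(tert-butyldiphenylsilyl)oxy]-2,6,10-trimethyldodeca-2,6-dien-1-ol | OC/C(C)=C\CC/C(C)=C/CC[C@@H](C)CCO[Si](c1ccccc1)(c1ccccc1)C(C)(C)C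
F4 | step 9 | {[(3R,6E,10Z)-12-bromo-3,7,11-trimethyldodeca-6,10-dien-1-yl]oxy}(tert-butyl)diphenylsilane | BrC/C(C)=C\CC/C(C)=C/CC[C@@H](C)CCO[Si](c1ccccc1)(c1ccccc1)C(C)(C)C
F5 | step 9 | 2-{(2Z,6E,10R)-12-[(tert-butyldiphenylsilyl)oxy]-2,6,10-trimethyldodeca-2,6-dien-1-yl}-1,3-dithiane | C1CSC(C/C(C)=C\CC/C(C)=C/CC[C@@H](C)CCO[Si](c2ccccc2)(c2ccccc2)C(C)(C)C)SC1
F6 | step 13 | (2S,4aR,8R,8aS)-8-{(3R)-5-[(tert-butyldiphenylsilyl)oxy]-3-methylpentyl}-4,4,7,8a-tetramethyl-1,2,3,4,4a,5,8,8a-octahydronaphthalen-2-yl 2-[bis(2,2,2-trifluoroethoxy)phosphoryl]propanoate | CC(C(=O)O[C@H]1CC(C)(C)[C@H]2CC=C(C)[C@@H](CC[C@@H](C)CCO[Si](c3ccccc3)(c3ccccc3)C(C)(C)C)[C@@]2(C)C1)P(=O)(OCC(F)(F)F)OCC(F)(F)F
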